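**Retrosynthetic overview**

1. Target 35 comes from 34 by a last, neutral hydrogenolysis of two benzyl ethers and of the (S)-1-phenylethyl acetal (the C–O bond at the lactol carbon is not broken); 34 comes from 33 by mild hydrolysis of two dimethyl acetals.
2. 33 is cut by a rhodium-catalysed (2+2+2) cycloaddition into diyne 24 and benzyloxyethyne 32. The feature used: in ring A the carbon carrying the diaryl-ether oxygen and the carbon carrying the ester carbonyl are neighbours, and both links end on adjacent oxygens (C4–O, C5–O) of ring B, so ring A and the seven-membered dioxepinone ring C can close together from a diyne hung on these two oxygens.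
3. 24 comes from the ring B/D phthalide: but-2-ynoate on C5–O (put on last), aryl ynol ether on C4–O made from an α-aryloxy ketone through its enol triflate; allyl on C5–O and silyl on C4–O tell the two oxygens apart.
4. Ring B/D comes from 2,4,5-trimethoxybenzoic acid 1: ortho-lithiation/formylation closes lactol ring D, demethylation follows, C3 is fixed as the separable (S)-1-phenylethyl acetal, and the only free ring position (C6) is formylated under magnesium phenoxide control.
5. Ring order: B (bought) → D (step 1) → A and C together (step 16).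

Key step: step 16

Remark: the free lactol carbon of the target can epimerise by ring–chain tautomerism in protic, acidic or basic media; it is therefore carried as the (S)-1-phenylethyl acetal and freed only in the last, neutral step, and the product is assumed to be handled cold and aprotic.
Numbering: ring B/D compounds are named as phthalides (C1 lactone carbonyl, C3 acetal carbon, C4–C7 ring B carbons); ring A is the methyl-bearing arene, ring C the seven-membered ring.

Step 1
Reactants: 1 2,4,5-trimethoxybenzoic acid
Product: 3 lactol 3-hydroxy-4,5,7-trimethoxyphthalide (racemic), via aryllithium carboxylate 2 (not isolated)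
Conditions: s-BuLi (2.2 equiv), TMEDA, THF, −78 °C; DMF, −78 °C → rt; aq. HCl
Reagents that add atoms: N,N-dimethylformamide CN(C)C=O
Why: Directed ortho-metalation, in which the lithium carboxylate and the C5 methoxy group together steer s-BuLi/TMEDA to C6, followed by formylation with DMF; the 2-formylbenzoic acid should close ring D as its lactol tautomer, with C3 racemic at this stage.

Step 2
Reactants: 3 lactol 3-hydroxy-4,5,7-trimethoxyphthalide
Product: 5 tetraacetate 3,4,5,7-tetraacetoxyphthalide (racemic), via tetrahydroxyphthalide 4 (not isolated)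
Conditions: BBr3 (6 equiv), CH2Cl2, −78 °C → rt; H2O, 0 °C, EtOAc extraction; crude 4, Ac2O, pyridine, DMAP (cat.), 0 °C → rt, argon
Reagents that add atoms: acetic anhydride CC(=O)OC(C)=O
Why: Lewis-acid cleavage of the three aryl methyl ethers, then peracetylation, which should turn the air-sensitive tetrol into a stable compound and make the lactol a pseudo-anomeric acetate ready for activation.

Step 3
Reactants: 5 tetraacetate 3,4,5,7-tetraacetoxyphthalide; 6 (S)-1-phenylethanol
Product: 8 acetal triacetate (3S)-4,5,7-triacetoxy-3-[(1S)-1-phenylethoxy]phthalide, via bromophthalide triacetate 7 (not isolated)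
Conditions: HBr (33% in AcOH), CH2Cl2, 0 °C → rt, evaporate; then 6 (1.5 equiv), Ag2CO3, 4 Å MS, CH2Cl2, −20 °C → rt; separation of the C3 epimers by chromatography or crystallisation
Reagents that add atoms: none
Why: Koenigs–Knorr substitution at the acyl-acetal carbon, in which the hydroxyl oxygen of 6 attacks the bromide under silver assistance so that the carbinol centre of 6 is untouched; C3 forms as both epimers and the wanted (3S) epimer 8 is separated from its (3R) epimer, its configuration to be assigned by X-ray crystallography.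

Step 4
Reactants: 8 acetal triacetate (3S)-4,5,7-triacetoxy-3-[(1S)-1-phenylethoxy]phthalide
Product: 9 triol (3S)-4,5,7-trihydroxy-3-[(1S)-1-phenylethoxy]phthalide
Conditions: NH4OAc (excess), MeOH/H2O (4:1), rt, argon; used at once
Reagents that add atoms: none
Why: Neutral solvolysis of aryl acetates, which are far more reactive than the hindered lactone acetal, so the auxiliary and C3 should stay intact.

Step 5
Reactants: 9 triol (3S)-4,5,7-trihydroxy-3-[(1S)-1-phenylethoxy]phthalide
Product: 10 allyl ether (3S)-5-(allyloxy)-4,7-dihydroxy-3-[(1S)-1-phenylethoxy]phthalide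
Conditions: allyl bromide (1.05 equiv), K2CO3 (1.0 equiv), DMF, 0 °C → rt, argon
Reagents that add atoms: allyl bromide C=CCBr
Why: Williamson etherification of the monoanion, expected at C5–OH because it is para to the lactone carbonyl (most acidic), not hydrogen-bonded and least hindered, as in the known 4-O-monoalkylation of 3,4-dihydroxybenzoates; C7–OH is chelated and C4–OH is shielded by the C3 acetal.

Step 6
Reactants: 10 allyl ether (3S)-5-(allyloxy)-4,7-dihydroxy-3-[(1S)-1-phenylethoxy]phthalide
Product: 11 aldehyde (3S)-5-(allyloxy)-6-formyl-4,7-dihydroxy-3-[(1S)-1-phenylethoxy]phthalide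
Conditions: MgCl2 (3 equiv), Et3N (6 equiv), (CH2O)n (8 equiv), THF, reflux, argon; cold aq. citric acid
Reagents that add atoms: paraformaldehyde (as formaldehyde) C=O
Why: Casnati–Skattebøl ortho-formylation, in which the magnesium phenoxide of C7–OH delivers formaldehyde to C6, the only unsubstituted ring position, and a second formaldehyde oxidises the benzylic alkoxide; the medium is basic, so the acetal is not touched.

Step 7
Reactants: 11 aldehyde (3S)-5-(allyloxy)-6-formyl-4,7-dihydroxy-3-[(1S)-1-phenylethoxy]phthalide
Product: 12 silyl ether (3S)-5-(allyloxy)-6-formyl-7-hydroxy-3-[(1S)-1-phenylethoxy]-4-(triisopropylsilyloxy)phthalide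
Conditions: i-Pr3SiCl (1.2 equiv), imidazole (2.5 equiv), DMF, rt → 40 °C
Reagents that add atoms: chlorotriisopropylsilane CC(C)[Si](Cl)(C(C)C)C(C)C
Why: Silylation of the only phenol that is not hydrogen-bonded; C7–OH is held by both the lactone and the formyl carbonyl and should not react.

Step 8
Reactants: 12 silyl ether (3S)-5-(allyloxy)-6-formyl-7-hydroxy-3-[(1S)-1-phenylethoxy]-4-(triisopropylsilyloxy)phthalide
Product: 13 benzyl ether (3S)-5-(allyloxy)-7-(benzyloxy)-6-formyl-3-[(1S)-1-phenylethoxy]-4-(triisopropylsilyloxy)phthalide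
Conditions: BnBr (1.5 equiv), K2CO3 (2 equiv), n-Bu4NI (cat.), DMF, 40 °C
Reagents that add atoms: benzyl bromide BrCc1ccccc1
Why: Williamson benzylation of the one remaining, chelated phenol under conditions that an aryl triisopropylsilyl ether tolerates.

Step 9
Reactants: 13 benzyl ether (3S)-5-(allyloxy)-7-(benzyloxy)-6-formyl-3-[(1S)-1-phenylethoxy]-4-(triisopropylsilyloxy)phthalide
Product: 14 dimethyl acetal (3S)-5-(allyloxy)-7-(benzyloxy)-6-(dimethoxymethyl)-3-[(1S)-1-phenylethoxy]-4-(triisopropylsilyloxy)phthalide
Conditions: HC(OMe)3 (5 equiv), MeOH, PPTS (10 mol%), rt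
Reagents that add atoms: trimethyl orthoformate COC(OC)OC; methanol CO
Why: Acid-catalysed acetalisation with orthoformate as water scavenger; the aldehyde is the only free carbonyl, and the acyl acetal and the silyl ether should be inert to pyridinium tosylate.

Step 10
Reactants: 14 dimethyl acetal (3S)-5-(allyloxy)-7-(benzyloxy)-6-(dimethoxymethyl)-3-[(1S)-1-phenylethoxy]-4-(triisopropylsilyloxy)phthalide; 15 3-bromo-1,1-dimethoxypropan-2-one
Product: 17 ketone (3S)-5-(allyloxy)-7-(benzyloxy)-6-(dimethoxymethyl)-4-(3,3-dimethoxy-2-oxopropoxy)-3-[(1S)-1-phenylethoxy]phthalide, via tetrabutylammonium phenoxide 16 (not isolated)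
Conditions: n-Bu4NF (1.05 equiv), THF, 0 °C; then 15 (1.3 equiv), 0 °C → rt
Reagents that add atoms: none
Why: Fluoride cleaves the aryl silyl ether to a naked phenoxide, which is alkylated in the same flask by the primary α-bromoketone (SN2, Williamson); C5–O is capped as the allyl ether, so no group can migrate.

Step 11
Reactants: 17 ketone (3S)-5-(allyloxy)-7-(benzyloxy)-6-(dimethoxymethyl)-4-(3,3-dimethoxy-2-oxopropoxy)-3-[(1S)-1-phenylethoxy]phthalide
Product: 20 ynol ether (3S)-5-(allyloxy)-7-(benzyloxy)-6-(dimethoxymethyl)-4-[(3,3-dimethoxyprop-1-yn-1-yl)oxy]-3-[(1S)-1-phenylethoxy]phthalide, via lithium enolate 18 (not isolated), via enol triflate 19 (not isolated)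
Conditions: LiN(SiMe3)2 (1.15 equiv), THF, −78 °C; PhNTf2 (1.2 equiv), −78 → −40 °C; t-BuOK (1.5 equiv), −78 °C; pH 7 buffer; Et3N-deactivated silica
Reagents that add atoms: none
Why: Known conversion of α-alkoxy ketones into ynol ethers: kinetic enolisation on the ArOCH2 side gives the chelated (Z)-enolate, O-triflation follows, and t-BuOK removes triflic acid by anti elimination; at −78 °C the lactone acetal and C3–H should not be attacked.

Step 12
Reactants: 20 ynol ether (3S)-5-(allyloxy)-7-(benzyloxy)-6-(dimethoxymethyl)-4-[(3,3-dimethoxyprop-1-yn-1-yl)oxy]-3-[(1S)-1-phenylethoxy]phthalide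
Product: 21 phenol (3S)-7-(benzyloxy)-6-(dimethoxymethyl)-4-[(3,3-dimethoxyprop-1-yn-1-yl)oxy]-5-hydroxy-3-[(1S)-1-phenylethoxy]phthalide
Conditions: Pd(PPh3)4 (5 mol%), morpholine (5 equiv), THF, rt; pH 7 buffer; used at once
Reagents that add atoms: none
Why: Tsuji–Trost deallylation: zerovalent palladium ionises the aryl allyl ether and morpholine traps the allyl fragment; the medium stays neutral to basic, so the ynol ether and the acetals should survive.

Step 13
Reactants: 21 phenol (3S)-7-(benzyloxy)-6-(dimethoxymethyl)-4-[(3,3-dimethoxyprop-1-yn-1-yl)oxy]-5-hydroxy-3-[(1S)-1-phenylethoxy]phthalide; 22 but-2-ynoic acid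
Product: 24 diyne (3S)-7-(benzyloxy)-6-(dimethoxymethyl)-4-[(3,3-dimethoxyprop-1-yn-1-yl)oxy]-3-[(1S)-1-phenylethoxy]phthalid-5-yl but-2-ynoate, via but-2-ynoic anhydride 23 (not isolated)
Conditions: 22 (2.2 equiv), DCC (1.1 equiv), CH2Cl2, 0 °C, filter; filtrate added to 21, i-Pr2NEt (1.5 equiv), DMAP (10 mol%), CH2Cl2, −20 °C
Reagents that add atoms: none
Why: Steglich-type acylation with the pre-formed symmetric anhydride, chosen because free carboxylic acids add to ynol ethers; the base-buffered, cold conditions should also spare the aryl ynoate.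

Step 14
Reactants: 25 benzyl alcohol; 26 trichloroethylene
Product: 29 benzyl (E)-1,2-dichlorovinyl ether, via potassium benzyloxide 27 (not isolated), via dichloroacetylene 28 (not isolated)
Conditions: KH (1.2 equiv), THF, 0 °C; then 26 (1.1 equiv), −50 °C → rt
Reagents that add atoms: none
Why: Known alkoxide addition–elimination on trichloroethylene: the alkoxide removes HCl to give dichloroacetylene and then adds to it in anti fashion, giving the (E)-dichlorovinyl ether.

Step 15
Reactants: 29 benzyl (E)-1,2-dichlorovinyl ether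
Product: 32 benzyloxyethyne, via benzyl chloroethynyl ether 30 (not isolated), via lithium benzyloxyacetylide 31 (not isolated)
Conditions: n-BuLi (2.3 equiv), Et2O, −78 → −40 °C; MeOH (1.2 equiv), −78 °C; cold aqueous wash; kept as a cold solution and used the same day
Reagents that add atoms: none
Why: Known alkoxyethyne synthesis: the first n-BuLi removes HCl, the second exchanges chlorine for lithium, and methanol protonates the acetylide; the product is kept cold because benzyl ynol ethers rearrange on warming.

Step 16
Reactants: 24 diyne (3S)-7-(benzyloxy)-6-(dimethoxymethyl)-4-[(3,3-dimethoxyprop-1-yn-1-yl)oxy]-3-[(1S)-1-phenylethoxy]phthalid-5-yl but-2-ynoate; 32 benzyloxyethyne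
Product: 33 protected depsidone (rings A to D; benzyl ethers on both phenols; dimethyl acetals on both formyl groups; (S)-1-phenylethyl acetal at the (S) lactol carbon)
Conditions: [Rh(cod)2]BF4 (10 mol%), (R)-H8-BINAP (10 mol%), CH2Cl2, H2 (1 atm, 30 min) then argon; 24 and 32 (3 equiv) in CH2Cl2 added over 3 h, rt
Reagents that add atoms: none
Why: The cationic monovalent rhodium bisphosphine complex binds the two tethered alkynes of 24 and couples them oxidatively to a trivalent rhodacyclopentadiene, joining the carbonyl-bearing ynoate carbon to the oxygen-bearing ynol ether carbon; 32 then inserts and C–C reductive elimination releases the arene and the catalyst. This is the known rhodium-catalysed (2+2+2) cyclotrimerisation of a tethered diyne with a monoalkyne, used here at the edge of its scope (five-atom tether, ynol ether partners). Ring C closes as a seven-membered ring in the oxidative coupling, an intramolecular union of the 1,8-diyne helped by the rigid ortho-phenylene backbone of ring B, and ring A closes as a six-membered ring in the final reductive elimination. No stereocentre is formed: C3 and the auxiliary are spectators, the dibenzodioxepinone is conformationally mobile, and the single-enantiomer ligand serves only to give one defined catalyst. The step needs regioselective insertion of 32: the nucleophilic CH terminus of the ynol ether should bond to the electrophilic methyl-bearing β-carbon of the ynoate, which puts the benzyloxy carbon next to the acetal-bearing carbon, while the tether fixes the bond between the ether-bearing and carbonyl-bearing carbons. Self-trimerisation of 32 is held back by feeding 24 and 32 slowly to the catalyst.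

Step 17
Reactants: 33 protected depsidone
Product: 34 dialdehyde (both dimethyl acetals opened; benzyl ethers and (S)-1-phenylethyl acetal kept)
Conditions: PPTS (20 mol%), acetone/H2O (10:1), rt
Reagents that add atoms: water O
Why: Mild acid hydrolysis of two electron-rich aryl dimethyl acetals; the acyl acetal at C3 ionises much less readily and the aryl ester and benzyl ethers are stable at this acidity.

Step 18
Reactants: 34 dialdehyde
Product: 35 target depsidone CNP0296574.1
Conditions: H2 (1 atm), 10% Pd/C, EtOAc, rt, stopped after uptake of 3 equiv; filtered through Celite and concentrated below 25 °C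
Reagents that add atoms: none
Why: Neutral hydrogenolysis of the two benzyl ethers and of the O–CH(CH3)Ph bond on its benzylic side; the C3–O bonds are not broken, so the (S) configuration set in step 3 is retained in the free lactol.

**Compound list**

1 | 2,4,5-trimethoxybenzoic acid | COc1cc(OC)c(C(=O)O)cc1OC | starting material
2 | lithium 6-lithio-2,4,5-trimethoxybenzoate | [Li]c1c(OC)c(OC)cc(OC)c1C(=O)O[Li] | intermediate
3 | 3-hydroxy-4,5,7-trimethoxyphthalide (racemic lactol) | COc1cc(OC)c2c(c1OC)C(O)OC2=O | intermediate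
4 | 3,4,5,7-tetrahydroxyphthalide (racemic) | Oc1cc(O)c2c(c1O)C(O)OC2=O | intermediate
5 | 3,4,5,7-tetraacetoxyphthalide (racemic) | CC(=O)Oc1cc(OC(C)=O)c2c(c1OC(C)=O)C(OC(C)=O)OC2=O | intermediate
6 | (S)-1-phenylethanol | C[C@H](O)c1ccccc1 | starting material
7 | 4,5,7-triacetoxy-3-bromophthalide (racemic) | CC(=O)Oc1cc(OC(C)=O)c2c(c1OC(C)=O)C(Br)OC2=O | intermediate
8 | (3S)-4,5,7-triacetoxy-3-[(1S)-1-phenylethoxy]phthalide | CC(=O)Oc1cc(OC(C)=O)c2c(c1OC(C)=O)[C@@H](O[C@@H](C)c1ccccc1)OC2=O | intermediate
9 | (3S)-4,5,7-trihydroxy-3-[(1S)-1-phenylethoxy]phthalide | Oc1cc(O)c2c(c1O)[C@@H](O[C@@H](C)c1ccccc1)OC2=O | intermediate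
10 | (3S)-5-(allyloxy)-4,7-dihydroxy-3-[(1S)-1-phenylethoxy]phthalide | C=CCOc1cc(O)c2c(c1O)[C@@H](O[C@@H](C)c1ccccc1)OC2=O | intermediate
11 | (3S)-5-(allyloxy)-6-formyl-4,7-dihydroxy-3-[(1S)-1-phenylethoxy]phthalide | C=CCOc1c(C=O)c(O)c2c(c1O)[C@@H](O[C@@H](C)c1ccccc1)OC2=O | intermediate
12 | (3S)-5-(allyloxy)-6-formyl-7-hydroxy-3-[(1S)-1-phenylethoxy]-4-(triisopropylsilyloxy)phthalide | C=CCOc1c(C=O)c(O)c2c(c1O[Si](C(C)C)(C(C)C)C(C)C)[C@@H](O[C@@H](C)c1ccccc1)OC2=O | intermediate
13 | (3S)-5-(allyloxy)-7-(benzyloxy)-6-formyl-3-[(1S)-1-phenylethoxy]-4-(triisopropylsilyloxy)phthalide | C=CCOc1c(C=O)c(OCc3ccccc3)c2c(c1O[Si](C(C)C)(C(C)C)C(C)C)[C@@H](O[C@@H](C)c1ccccc1)OC2=O | intermediate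
14 | (3S)-5-(allyloxy)-7-(benzyloxy)-6-(dimethoxymethyl)-3-[(1S)-1-phenylethoxy]-4-(triisopropylsilyloxy)phthalide | C=CCOc1c(C(OC)OC)c(OCc3ccccc3)c2c(c1O[Si](C(C)C)(C(C)C)C(C)C)[C@@H](O[C@@H](C)c1ccccc1)OC2=O | intermediate
15 | 3-bromo-1,1-dimethoxypropan-2-one | COC(OC)C(=O)CBr | starting material
16 | tetrabutylammonium C4-phenoxide of desilylated 14 | C=CCOc1c(C(OC)OC)c(OCc3ccccc3)c2c(c1[O-])[C@@H](O[C@@H](C)c1ccccc1)OC2=O.CCCC[N+](CCCC)(CCCC)CCCC | intermediate
17 | (3S)-5-(allyloxy)-7-(benzyloxy)-6-(dimethoxymethyl)-4-(3,3-dimethoxy-2-oxopropoxy)-3-[(1S)-1-phenylethoxy]phthalide | C=CCOc1c(C(OC)OC)c(OCc3ccccc3)c2c(c1OCC(=O)C(OC)OC)[C@@H](O[C@@H](C)c1ccccc1)OC2=O | intermediate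
18 | lithium (Z)-enolate of 17 | C=CCOc1c(C(OC)OC)c(OCc3ccccc3)c2c(c1O/C=C(\O[Li])C(OC)OC)[C@@H](O[C@@H](C)c1ccccc1)OC2=O | intermediate
19 | (Z)-enol triflate of 17 | C=CCOc1c(C(OC)OC)c(OCc3ccccc3)c2c(c1O/C=C(\OS(=O)(=O)C(F)(F)F)C(OC)OC)[C@@H](O[C@@H](C)c1ccccc1)OC2=O | intermediate
20 | (3S)-5-(allyloxy)-7-(benzyloxy)-6-(dimethoxymethyl)-4-[(3,3-dimethoxyprop-1-yn-1-yl)oxy]-3-[(1S)-1-phenylethoxy]phthalide | C=CCOc1c(C(OC)OC)c(OCc3ccccc3)c2c(c1OC#CC(OC)OC)[C@@H](O[C@@H](C)c1ccccc1)OC2=O | intermediate
21 | (3S)-7-(benzyloxy)-6-(dimethoxymethyl)-4-[(3,3-dimethoxyprop-1-yn-1-yl)oxy]-5-hydroxy-3-[(1S)-1-phenylethoxy]phthalide | Oc1c(C(OC)OC)c(OCc3ccccc3)c2c(c1OC#CC(OC)OC)[C@@H](O[C@@H](C)c1ccccc1)OC2=O | intermediate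
22 | but-2-ynoic acid | CC#CC(=O)O | starting material
23 | but-2-ynoic anhydride | CC#CC(=O)OC(=O)C#CC | intermediate
24 | (3S)-7-(benzyloxy)-6-(dimethoxymethyl)-4-[(3,3-dimethoxyprop-1-yn-1-yl)oxy]-3-[(1S)-1-phenylethoxy]phthalid-5-yl but-2-ynoate (diyne) | CC#CC(=O)Oc1c(C(OC)OC)c(OCc3ccccc3)c2c(c1OC#CC(OC)OC)[C@@H](O[C@@H](C)c1ccccc1)OC2=O | intermediate
25 | benzyl alcohol | OCc1ccccc1 | starting material
26 | trichloroethylene | ClC=C(Cl)Cl | starting material
27 | potassium benzyloxide | [K+].[O-]Cc1ccccc1 | intermediate
28 | dichloroacetylene | ClC#CCl | intermediate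
29 | benzyl (E)-1,2-dichlorovinyl ether | Cl/C=C(/Cl)OCc1ccccc1 | intermediate
30 | benzyl chloroethynyl ether | ClC#COCc1ccccc1 | intermediate
31 | lithium benzyloxyacetylide | [Li]C#COCc1ccccc1 | intermediate
32 | benzyloxyethyne | C#COCc1ccccc1 | intermediate
33 | protected depsidone (bis-benzyl ether, bis-dimethyl acetal, (S)-1-phenylethyl acetal, lactol carbon S) | Cc1cc(OCc2ccccc2)c(C(OC)OC)c2c1C(=O)Oc1c(C(OC)OC)c(OCc3ccccc3)c3c(c1O2)[C@@H](O[C@@H](C)c1ccccc1)OC3=O | intermediate
34 | dialdehyde (bis-benzyl ether, (S)-1-phenylethyl acetal, lactol carbon S) | Cc1cc(OCc2ccccc2)c(C=O)c2c1C(=O)Oc1c(C=O)c(OCc3ccccc3)c3c(c1O2)[C@@H](O[C@@H](C)c1ccccc1)OC3=O | intermediate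
35 | CNP0296574.1 (lactol carbon S) | Cc1cc(O)c(C=O)c2c1C(=O)Oc1c(C=O)c(O)c3c(c1O2)[C@@H](O)OC3=O | target

**Step count**

Total: 18 steps. Longest linear sequence: 16 steps (steps 1–13 and 16–18); the benzyloxyethyne branch is steps 14–15.

**Steps most likely to fail**

Step 16. Closure of the seven-membered ring may be slow, so that the terminal ynol ether 32 trimerises with itself or adds twice to the ynoate, or 32 may insert in the reverse orientation. The fallback sets out from diyne 24 and lithium acetylide 31 and comes back to the route at dialdehyde 34. Acetylide 31 is quenched with Me3SiCl in place of methanol to give benzyl (trimethylsilyl)ethynyl ether F1, an internal alkyne that does not readily trimerise with itself and whose bulky silyl group is steered to the position beside the small methyl-bearing carbon. Cycloaddition of F1 with 24 under the same rhodium catalyst ((CH2Cl)2, rt → 40 °C) would give the ring A C-silylated protected depsidone F2. CF3CO2H in wet CH2Cl2 at 0 °C should then remove the silyl group by ipso-protonation (that carbon is ortho to the benzyloxy and para to the aryloxy group) and hydrolyse both dimethyl acetals in the same operation, giving 34.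

Step 11. The amide or alkoxide base may attack the lactone acetal (ring opening or loss of configuration at C3) faster than the enolate is triflated, or the enol triflate may eliminate sluggishly. The fallback sets out from silyl ether 14 and comes back at ynol ether 20. Desilylation with n-Bu4NF and neutral work-up gives the C4 phenol F3. 2,2-Dimethoxyacetaldehyde with CBr4 and PPh3 gives 1,1-dibromo-3,3-dimethoxyprop-1-ene F4. Copper-catalysed C–O coupling of F3 with F4 (CuI, 2,2'-bipyridine, K3PO4, toluene, 100 °C) would give the (Z)-α-bromo enol ether F5, in which H and Br are anti. t-BuOK (THF, −40 → 0 °C) should then remove HBr to give 20 without any ketone enolate or triflating agent.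

Step 18. The palladium catalyst may also reduce the two formyl groups or the ring-opened lactol (over-reduction to hydroxymethyl, methyl or phthalide). The fallback sets out from protected depsidone 33 and goes straight to target 35. Hydrogenolysis is run first on 33 (H2, Pd/C, EtOAc with a little Et3N, rt), while both aldehydes are still masked, to give the debenzylated bis(dimethyl acetal) F6 with free phenols and free (S)-lactol. The two acetals, now ortho to free phenols and very labile, are opened last in cold wet acetone buffered near pH 5 (NaH2PO4), giving 35.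

**Further compounds**

F1 | step 16 | benzyl (trimethylsilyl)ethynyl ether | C[Si](C)(C)C#COCc1ccccc1
F2 | step 16 | protected depsidone with Me3Si on the ring A carbon between the methyl-bearing and benzyloxy-bearing carbons | Cc1c([Si](C)(C)C)c(OCc2ccccc2)c(C(OC)OC)c2c1C(=O)Oc1c(C(OC)OC)c(OCc3ccccc3)c3c(c1O2)[C@@H](O[C@@H](C)c1ccccc1)OC3=O
F3 | step 11 | (3S)-5-(allyloxy)-7-(benzyloxy)-6-(dimethoxymethyl)-4-hydroxy-3-[(1S)-1-phenylethoxy]phthalide | C=CCOc1c(C(OC)OC)c(OCc3ccccc3)c2c(c1O)[C@@H](O[C@@H](C)c1ccccc1)OC2=O
F4 | step 11 | 1,1-dibromo-3,3-dimethoxyprop-1-ene | COC(OC)C=C(Br)Br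
F5 | step 11 | (3S)-5-(allyloxy)-7-(benzyloxy)-4-{[(Z)-1-bromo-3,3-dimethoxyprop-1-en-1-yl]oxy}-6-(dimethoxymethyl)-3-[(1S)-1-phenylethoxy]phthalide | C=CCOc1c(C(OC)OC)c(OCc3ccccc3)c2c(c1O/C(Br)=C/C(OC)OC)[C@@H](O[C@@H](C)c1ccccc1)OC2=O
F6 | step 18 | debenzylated bis(dimethyl acetal) of the target with free (S)-lactol | Cc1cc(O)c(C(OC)OC)c2c1C(=O)Oc1c(C(OC)OC)c(O)c3c(c1O2)[C@@H](O)OC3=O
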